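## Structural features

The target is a sesquilignan made of three guaiacyl units. Ring A is joined through a CH2 group to C4 of an oxolane (O1, C2–C5). C2 of the oxolane is bonded to C5′ of a 7′-methoxy-2′,3′-dihydrobenzofuran (ring B fused to O1′–C2′–C3′), and C2′ carries ring C. The oxolane has three contiguous stereocentres: C2 (H, benzofuranyl), C3 (H, CH2OH) and C4 (OH, ring-A benzyl). Aryl, hydroxymethyl and benzyl lie on one face and the tertiary hydroxyl on the other (2R,3R,4S). The dihydrobenzofuran has two contiguous centres, C2′ (ring C) and C3′ (CH2OH), which are cis (2′R,3′R). Ring B insulates the two arrays from each other, so each needs its own absolute control. The fragile elements are: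

- the two benzylic C–O bonds para to oxygenated arenes (C2–O1 and C2′–O1′), which can ionise or be hydrogenolysed;
- the cis arrangement at C2′/C3′, which is the less stable one and is lost by ring opening under acid or strong base;
- the tertiary β-hydroxy ether at C4 and the two oxidation-prone free phenols.

The real difficulty is C4, a fully substituted carbinol that is neither benzylic nor next to a carbonyl, inside an all-cis and therefore contra-thermodynamic oxolane. The key step uses the fact that C4 is a tertiary alcohol flanked by the O1-bound methylene C5 and by C3, which bears a one-carbon substituent and is bonded to C2. That is the pattern left when the C2/C3 unit of a β-keto ester is annulated onto the carbonyl carbon (C4) and the halomethyl carbon (C5) of an α-halomethyl ketone and the final dehydration is withheld.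

## Logic of the disconnections

**17 ⇒ 16.** No skeletal bond is cut. The two CH2OH groups (on C3 and C3′) are read as ethyl esters and the two phenolic O–H bonds as O–acetyl bonds. The reason is that one hydride reagent removes all four ester-type groups, so reduction and deprotection coincide. The gain is that no silyl groups and no separate unmasking step are needed, and the electron-withdrawing groups on C3′ and ring C make the C2′–O1′ bond harder to ionise. The demand is that reduction be faster than epimerisation at C3 and C3′ (both α to an ester) and that the C4 carbinol not open by retro-aldol.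

**16 ⇒ 15.** The C2–H and C3–H bonds are removed, restoring the C2=C3 double bond. The reason is that two of the three oxolane centres then follow from one syn addition steered by C4. The gain is that C4 is the only stereochemical problem left in the oxolane. The demand is delivery of hydrogen to a tetrasubstituted push–pull alkene from the face of the C4 hydroxyl, with no hydrogenolysis of benzylic C–O bonds and no arene saturation.

**15 ⇒ 8 + 13 (through 14).** C3–C4 and O1–C5 are cut. The reason is the retron named above: a tertiary carbinol between an O-bound methylene and the α-carbon of a β-keto ester. The gain is a ring, two skeletal bonds and the quaternary centre in one convergent step joining two fragments of similar size. The demand is carbonyl addition before alkylation, facial control at an unactivated ketone, ring closure through oxygen, and no dehydration to the furan.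

**13 ⇒ 10 ⇒ 9 (through 11 and 12).** The C4–C5 bond (carbonyl carbon to bromomethyl carbon) and the C5–Br bond are cut, then the acetyl–O bond. The reason is that an arylacetic acid already holds ring A, its CH2 and C4. The gain is two steps from a commodity acid. The demand is that bromine end up only on the terminal carbon and that the aryl acetate survive brief acid.

**8 ⇒ 7 + 5.** The C2–C3 bond is cut: C2 is the formyl carbon of 7, and C3 with its ester comes from 5. The reason is one-step homologation of an aldehyde to a β-keto ester. The gain is that the handle on ring B is a simple formyl group. The demand is hydride shift, not aryl shift, and a Lewis acid too weak to ionise C2′–O1′.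

**7 ⇒ 6.** The C2′–C3′ bond is cut. The reason is that insertion of a carbenoid at C3′ into the O1′–CH2–aryl C–H bond sets both ring-B stereocentres, cis, under catalyst control. The gain is an acyclic aryl benzyl ether. The demand is enantiotopic C–H selection and a ring closure faster than any capture of the carbenoid by the free formyl group.

**6 ⇒ 4 + 5.** The C3a′–C3′ aryl–carbon bond is cut. The reason is that an aryl iodide couples directly with the C–H bond of 5, so no arylacetate or diazo-transfer step is needed. The demand is that formyl and acetate groups tolerate the coupling.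

**4 ⇒ 3 + 2; 2 ⇒ 1.** The O1′–C2′ ether bond is cut, then the benzylic C–O bond is traced to a formyl group. The reason is that the acidic, hindered phenol of 3 is an ideal partner for a neutral etherification. The gain is three commercial aromatics. The demand is that the aryl acetate survive a borohydride reduction.

## Other disconnections considered

**Alternative 1:** The cut is made in the oxolane at O1 (O1–C2 and O1–C5), read as a γ-lactone that arises by oxygen insertion into the prochiral cyclobutanone A1, 3-(ring-A benzyl)-3-(triethylsilyloxy)cyclobutanone. In the forward step a flavin- and NADPH-dependent Baeyer–Villiger monooxygenase of the cyclohexanone monooxygenase type adds its peroxide to the carbonyl carbon (future C2). One of the two enantiotopic methylenes (future C5) migrates, giving lactone A2 with C4 set.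

- In its favour: enzymatic desymmetrisation of 3-substituted cyclobutanones is an established reaction class. The quaternary carbinol is made with no other stereocentre present, the phenol can stay free, and the oxidant is air.
- Against it here: the enzyme must tell a silyloxy group from a benzyl group at a centre two bonds from the reacting carbon, and acceptance of so large a 3,3-disubstituted substrate is uncertain. The triethylsilyl ether is exposed to buffer. A1 needs its own cycloaddition–dechlorination sequence. A2 contains only C4: the C2–aryl bond (aryl-metal addition to the lactone carbonyl and reduction at the anomeric carbon) and the C3 hydroxymethyl group remain, each with its own stereochemical question, and the aryl-metal species cannot carry an ester at C3′.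
- Comparison: structurally the alternative isolates the hardest centre, whereas the chosen plan creates it while joining the two halves. Mechanistically an enzyme pocket replaces a hydrogen-bonding amine. On precedent for setting C4 the alternative is the better of the two. On convergence, on the number of centres that follow automatically (C2 and C3 from one hydrogenation of 15) and on step count after the key step (two after 15, clearly more after A2), the chosen plan is ahead.

**Alternative 2:** The cut is the C2′–C3′ bond of the dihydrobenzofuran. In the forward step dirhodium tetrakis[N-phthaloyl-(S)-tert-leucinate], Rh2(S-PTTL)4 (divalent rhodium), decomposes the aryldiazoacetate A3. The carbenoid carbon inserts into the C–H bond of the O1′–CH2–aryl group to give the cis bromo ester A4.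

- In its favour: this is a known, highly cis- and enantioselective reaction class for exactly this ring, it sets C2′ and C3′ together, and bromine is inert to both diazo chemistry and the carbenoid.
- Against it here: it solves the easier of the two stereo-arrays and leaves the oxolane untouched. The C5′–Br bond must later become the C5′–C2 bond, which means reducing and protecting the C3′ ester before any metalation and then introducing C2 at the right oxidation level.
- Comparison: the chosen route uses the same ring closure as its supporting step 4, with a formyl group where A4 has bromine, so on ring B itself the two plans are equal. The alternative is better in one respect: bromine cannot intercept the carbenoid, whereas the formyl group of 6 could. The chosen plan is better in step economy, because the formyl carbon of 7 is already C2 of the oxolane and passes to 8 in one step, and because the ester at C3′ need not be reduced early.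

**Alternative 3:** The cuts are C3–CH2 (exocyclic), C4–C5 and O1–C5, leading back to the propargylic alcohol A5, whose carbinol carbon is C2 and whose alkyne carbons are C3 and C4. In the forward step the alkoxide of A5 directs the CuI-catalysed (monovalent copper) anti addition of (isopropoxydimethylsilyl)methylmagnesium chloride A6. The silylmethyl group goes to C3 and magnesium to C4. CO2 captures the alkenylmagnesium and lactonisation gives butenolide A7.

- In its favour: every bond-forming event is known chemistry, three components are joined in one flask, the silylmethyl group is a masked hydroxymethyl (Tamao–Fleming oxidation), and C2 can be set early by asymmetric alkynylation at the ring-B formyl carbon.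
- Against it here: A7 has C3=C4 as a tetrasubstituted alkene and C5 as a carbonyl. C3–H and C4–OH must therefore be installed by conjugate reduction and hydroxylation of a hindered lactone enolate, controlled only by C2. The lactone must then be reduced to the cyclic ether (typically an acid-promoted silane reduction that endangers both benzylic C–O bonds), and the silicon must be oxidised. The Grignard reagent also forces C3′ to travel as a protected alcohol.
- Comparison: on precedent of the key step and on early control of C2 the alternative is the better. Structurally, the chosen annulation delivers C4 as a carbinol and C5 as a methylene directly, so no redox corrections follow. Mechanistically, stereocontrol by one catalyst-set centre (C4) followed by syn hydrogenation is simpler than three sequential substrate-controlled events. In steps after the key step the chosen plan is clearly shorter.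

Key step: step 8

Assumption: the sense of induction of Rh2(S-PTTL)4 (step 4) is taken to be the one drawn; if it gives the opposite sense, Rh2(R-PTTL)4 is used and nothing else changes. For the squaramide (step 8) the sense is to be established on the first run.

Remark on the structures: re-derivation from the stereodescriptors shows a cis dihydrobenzofuran (2′R,3′R) and a 2R,3R,4S oxolane with aryl, CH2OH and benzyl on one face; no atom or descriptor needed correction. Two spectator features of the key-step partners are chosen on purpose, with the skeleton and the bonds formed unchanged: C3′ is carried as its ethyl ester and both phenols as acetates, so that the last hydride step reduces and deprotects at once.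

## Route

Step 1
Reactants: 1 4-formyl-2-methoxyphenyl acetate (vanillin acetate)
Product: 2 4-(hydroxymethyl)-2-methoxyphenyl acetate
Conditions: NaBH4, THF/EtOH, 0 °C; dilute HCl quench
Reagents that add atoms: none
Why: Chemoselective borohydride reduction of the aryl aldehyde; at 0 °C with short contact the aldehyde is reduced much faster than the aryl acetate is cleaved, and the acid quench prevents acetyl transfer.

Step 2
Reactants: 3 5-iodovanillin (4-hydroxy-3-iodo-5-methoxybenzaldehyde); 2 4-(hydroxymethyl)-2-methoxyphenyl acetate
Product: 4 4-[(4-formyl-2-iodo-6-methoxyphenoxy)methyl]-2-methoxyphenyl acetate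
Conditions: PPh3, DIAD, THF, 0 °C → rt
Reagents that add atoms: none
Why: Mitsunobu etherification: the acidic phenol of 3 (ortho iodine, para formyl) is a good pronucleophile and displaces the oxyphosphonium of the primary benzylic alcohol by SN2; neutral conditions spare the acetate and avoid a labile benzylic bromide.

Step 3
Reactants: 4 4-[(4-formyl-2-iodo-6-methoxyphenoxy)methyl]-2-methoxyphenyl acetate; 5 ethyl diazoacetate
Product: 6 ethyl 2-[2-{[4-(acetyloxy)-3-methoxyphenyl]methoxy}-5-formyl-3-methoxyphenyl]-2-diazoacetate
Conditions: Pd(PPh3)4 (5 mol%), Ag2CO3 (0.5 equiv), Et3N, toluene, rt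
Reagents that add atoms: none
Why: Palladium-catalysed cross-coupling of an aryl iodide with the C–H bond of a diazoacetate: oxidative addition to zerovalent palladium, silver- and base-assisted transfer of the deprotonated diazoacetate and reductive elimination give the aryldiazoacetate with the diazo group intact; room temperature keeps carbene formation from the product negligible.

Step 4
Reactants: 6 ethyl 2-[2-{[4-(acetyloxy)-3-methoxyphenyl]methoxy}-5-formyl-3-methoxyphenyl]-2-diazoacetate
Product: 7 ethyl cis-(2R,3S)-2-[4-(acetyloxy)-3-methoxyphenyl]-5-formyl-7-methoxy-2,3-dihydro-1-benzofuran-3-carboxylate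
Conditions: Rh2(S-PTTL)4 (1 mol%), toluene (0.02 M), −60 °C
Reagents that add atoms: none
Why: Intramolecular 1,5 C–H insertion of a donor/acceptor carbenoid of divalent rhodium into the ether-activated benzylic C–H bond, a known route to cis-2-aryl-2,3-dihydrobenzofuran-3-carboxylates; the phthalimido carboxylate ligands select one of the two enantiotopic benzylic hydrogens and the concerted insertion places aryl and ester cis, setting C2′ (R) and C3′ (S) together.

Step 5
Reactants: 7 ethyl cis-(2R,3S)-2-[4-(acetyloxy)-3-methoxyphenyl]-5-formyl-7-methoxy-2,3-dihydro-1-benzofuran-3-carboxylate; 5 ethyl diazoacetate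
Product: 8 ethyl cis-(2R,3S)-2-[4-(acetyloxy)-3-methoxyphenyl]-5-(3-ethoxy-3-oxopropanoyl)-7-methoxy-2,3-dihydro-1-benzofuran-3-carboxylate
Conditions: SnCl2 (10 mol%), CH2Cl2, rt
Reagents that add atoms: none
Why: Roskamp homologation: the diazo carbon adds to the tin-activated aldehyde and the diazonium betaine loses N2 with 1,2-hydride shift to give the β-keto ester; the weak Lewis acid (divalent tin), the C3′ ester and the acetoxy group on ring C all disfavour ionisation of C2′–O1′, so the cis ring should be kept.

Step 6
Reactants: 9 homovanillic acid [2-(4-hydroxy-3-methoxyphenyl)acetic acid]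
Product: 10 2-[4-(acetyloxy)-3-methoxyphenyl]acetic acid
Conditions: Ac2O, 2 M NaOH, H2O, 0 °C; then HCl to pH 2
Reagents that add atoms: acetic anhydride, CC(=O)OC(C)=O
Why: Schotten–Baumann acetylation: in cold aqueous base the phenoxide is acylated selectively, any mixed anhydride at the carboxylate is hydrolysed, and acidification returns the free acid.

Step 7
Reactants: 10 2-[4-(acetyloxy)-3-methoxyphenyl]acetic acid
Product: 13 4-(3-bromo-2-oxopropyl)-2-methoxyphenyl acetate, via acid chloride 11 (not isolated), via diazoketone 12 (not isolated)
Conditions: (COCl)2, DMF (cat.), CH2Cl2, 0 °C → rt; CH2N2, Et2O, 0 °C; 48% aq. HBr, 0 °C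
Reagents that add atoms: diazomethane, C=[N+]=[N-]; hydrogen bromide, Br
Why: Acylation of diazomethane by the acid chloride (first stage of the Arndt–Eistert sequence) gives the diazoketone, which HBr protonates at carbon before bromide displaces N2, so bromine goes only to the terminal carbon; cold, brief acid keeps the acetate and prevents migration of bromine to the benzylic position.

Step 8
Reactants: 8 ethyl cis-(2R,3S)-2-[4-(acetyloxy)-3-methoxyphenyl]-5-(3-ethoxy-3-oxopropanoyl)-7-methoxy-2,3-dihydro-1-benzofuran-3-carboxylate; 13 4-(3-bromo-2-oxopropyl)-2-methoxyphenyl acetate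
Product: 15 ethyl (2R,3S)-2-[4-(acetyloxy)-3-methoxyphenyl]-5-[(4S)-4-{[4-(acetyloxy)-3-methoxyphenyl]methyl}-3-(ethoxycarbonyl)-4-hydroxy-4,5-dihydrofuran-2-yl]-7-methoxy-2,3-dihydro-1-benzofuran-3-carboxylate, via bromohydrin aldol adduct 14 (not isolated)
Conditions: quinidine- or quinine-derived 9-epi squaramide 3-{[3,5-bis(trifluoromethyl)phenyl]amino}-4-[(6′-methoxycinchonan-9-yl)amino]cyclobut-3-ene-1,2-dione (10 mol%, the pseudoenantiomer that delivers 15), 1,8-bis(dimethylamino)naphthalene (1.1 equiv), CH2Cl2, −20 °C
Reagents that add atoms: none
Why: Proposed new method: the quinuclidine nitrogen deprotonates keto ester 8 to an ammonium enolate while the squaramide N–H bonds hold the carbonyl oxygen of 13, so C3 adds to the ketone (C3–C4) inside a chiral ternary complex to give bromohydrin 14; this aldol step is reversible, and the enol oxygen of the aryl ketone then displaces bromide from the adjacent CH2 (O1–C5, 5-exo-tet SN2, or the same connectivity through 3-exo-tet epoxide closure and 5-exo-tet opening), which is irreversible and removes one C4 configuration from the equilibrium. The closest known reaction types are the cinchona-catalysed asymmetric interrupted Feist–Benary reaction of 1,3-dicarbonyl compounds with α-bromo α-keto esters and the racemic amine-mediated reaction with simple α-haloketones; what is new is facial control at an unactivated, enolisable ketone. The one new stereocentre, C4 (S), is under catalyst control: C2′ and C3′ are too remote to interfere, so the outcome appears as a diastereomer ratio set by the catalyst. The step needs carbonyl addition to outrun SN2 attack of the enolate carbon on CH2Br; this is secured by an amine base without a metal counter-ion, by inductive activation of the carbonyl by the α-bromine and by hydrogen-bond activation. A squaramide replaces a thiourea because thioureas are S-alkylated by α-bromoketones, and the naphthalene diamine, a kinetically slow and non-alkylatable base, takes up HBr so that the chiral amine turns over. Closure through the ketone enol oxygen, not through C3 or the ester oxygen, follows from ring size, since attack by C3 would give a cyclopropane. The product is a vinylogous carbonate whose conjugation disfavours loss of the C4 hydroxyl, so the furan should not form if acid is excluded on work-up; the C3′ hydrogen is far less acidic than the keto ester and should not be touched by the amine.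

Step 9
Reactants: 15 ethyl (2R,3S)-2-[4-(acetyloxy)-3-methoxyphenyl]-5-[(4S)-4-{[4-(acetyloxy)-3-methoxyphenyl]methyl}-3-(ethoxycarbonyl)-4-hydroxy-4,5-dihydrofuran-2-yl]-7-methoxy-2,3-dihydro-1-benzofuran-3-carboxylate
Product: 16 ethyl (2R,3S)-2-[4-(acetyloxy)-3-methoxyphenyl]-5-[(2R,3R,4S)-4-{[4-(acetyloxy)-3-methoxyphenyl]methyl}-3-(ethoxycarbonyl)-4-hydroxyoxolan-2-yl]-7-methoxy-2,3-dihydro-1-benzofuran-3-carboxylate
Conditions: H2 (3 atm), 5% Rh/Al2O3, EtOAc, rt
Reagents that add atoms: none
Why: Heterogeneous hydrogenation of a cyclic β-alkoxyacrylate: the alkene should adsorb on the face of C4 that carries the small hydroxyl (the benzyl group shields the other face and the hydroxyl can anchor to the surface), and syn addition from that face places the C2 aryl and C3 ester cis to each other and to the benzyl group (2R,3R); Rh/Al2O3 is chosen for its low tendency to hydrogenolyse benzylic C–O bonds, and the alkene has no allylic hydrogen, so it cannot migrate.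

Step 10
Reactants: 16 ethyl (2R,3S)-2-[4-(acetyloxy)-3-methoxyphenyl]-5-[(2R,3R,4S)-4-{[4-(acetyloxy)-3-methoxyphenyl]methyl}-3-(ethoxycarbonyl)-4-hydroxyoxolan-2-yl]-7-methoxy-2,3-dihydro-1-benzofuran-3-carboxylate
Product: 17 (3S,4R,5R)-3-[(4-hydroxy-3-methoxyphenyl)methyl]-5-[(2R,3R)-2-(4-hydroxy-3-methoxyphenyl)-3-(hydroxymethyl)-7-methoxy-2,3-dihydro-1-benzofuran-5-yl]-4-(hydroxymethyl)oxolan-3-ol (route numbering 2R,3R,4S; the target)
Conditions: LiBH4 (8 equiv), THF, MeOH (cat.), 0 °C → rt; aq. NH4Cl
Reagents that add atoms: none
Why: Hydride reduction of both ethyl esters to primary alcohols with reductive cleavage of the two aryl acetates in the same operation; the reagent is weakly basic and reduction is faster than enolisation, so C3 and C3′ should keep their configuration, and the tertiary alkoxide is held as a borate, which suppresses retro-aldol opening.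

## Compound list

1 | 4-formyl-2-methoxyphenyl acetate (vanillin acetate) | CC(=O)Oc1ccc(C=O)cc1OC | starting material
2 | 4-(hydroxymethyl)-2-methoxyphenyl acetate | CC(=O)Oc1ccc(CO)cc1OC | intermediate
3 | 5-iodovanillin | COc1cc(C=O)cc(I)c1O | starting material
4 | 4-[(4-formyl-2-iodo-6-methoxyphenoxy)methyl]-2-methoxyphenyl acetate | COc1cc(C=O)cc(I)c1OCc1ccc(OC(C)=O)c(OC)c1 | intermediate
5 | ethyl diazoacetate | CCOC(=O)C=[N+]=[N-] | starting material
6 | ethyl 2-[2-{[4-(acetyloxy)-3-methoxyphenyl]methoxy}-5-formyl-3-methoxyphenyl]-2-diazoacetate | CCOC(=O)C(=[N+]=[N-])c1cc(C=O)cc(OC)c1OCc1ccc(OC(C)=O)c(OC)c1 | intermediate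
7 | ethyl cis-(2R,3S)-2-[4-(acetyloxy)-3-methoxyphenyl]-5-formyl-7-methoxy-2,3-dihydro-1-benzofuran-3-carboxylate | O=Cc1cc(OC)c2c(c1)[C@H](C(=O)OCC)[C@H](c1ccc(OC(C)=O)c(OC)c1)O2 | intermediate
8 | ethyl cis-(2R,3S)-2-[4-(acetyloxy)-3-methoxyphenyl]-5-(3-ethoxy-3-oxopropanoyl)-7-methoxy-2,3-dihydro-1-benzofuran-3-carboxylate | CCOC(=O)CC(=O)c1cc(OC)c2c(c1)[C@H](C(=O)OCC)[C@H](c1ccc(OC(C)=O)c(OC)c1)O2 | intermediate
9 | homovanillic acid | COc1cc(CC(=O)O)ccc1O | starting material
10 | 2-[4-(acetyloxy)-3-methoxyphenyl]acetic acid | COc1cc(CC(=O)O)ccc1OC(C)=O | intermediate
11 | 2-[4-(acetyloxy)-3-methoxyphenyl]acetyl chloride | COc1cc(CC(=O)Cl)ccc1OC(C)=O | intermediate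
12 | 4-(3-diazo-2-oxopropyl)-2-methoxyphenyl acetate | COc1cc(CC(=O)C=[N+]=[N-])ccc1OC(C)=O | intermediate
13 | 4-(3-bromo-2-oxopropyl)-2-methoxyphenyl acetate | COc1cc(CC(=O)CBr)ccc1OC(C)=O | intermediate
14 | ethyl (2R,3S)-2-[4-(acetyloxy)-3-methoxyphenyl]-5-[(3S)-3-{[4-(acetyloxy)-3-methoxyphenyl]methyl}-4-bromo-2-(ethoxycarbonyl)-3-hydroxybutanoyl]-7-methoxy-2,3-dihydro-1-benzofuran-3-carboxylate (either configuration at the α-carbon) | COc1cc(C[C@@](O)(CBr)C(C(=O)OCC)C(=O)c2cc(OC)c3c(c2)[C@H](C(=O)OCC)[C@H](c2ccc(OC(C)=O)c(OC)c2)O3)ccc1OC(C)=O | intermediate
15 | ethyl (2R,3S)-2-[4-(acetyloxy)-3-methoxyphenyl]-5-[(4S)-4-{[4-(acetyloxy)-3-methoxyphenyl]methyl}-3-(ethoxycarbonyl)-4-hydroxy-4,5-dihydrofuran-2-yl]-7-methoxy-2,3-dihydro-1-benzofuran-3-carboxylate | COc1cc(C[C@@]2(O)COC(c3cc(OC)c4c(c3)[C@H](C(=O)OCC)[C@H](c3ccc(OC(C)=O)c(OC)c3)O4)=C2C(=O)OCC)ccc1OC(C)=O | intermediate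
16 | ethyl (2R,3S)-2-[4-(acetyloxy)-3-methoxyphenyl]-5-[(2R,3R,4S)-4-{[4-(acetyloxy)-3-methoxyphenyl]methyl}-3-(ethoxycarbonyl)-4-hydroxyoxolan-2-yl]-7-methoxy-2,3-dihydro-1-benzofuran-3-carboxylate | COc1cc(C[C@@]2(O)CO[C@@H](c3cc(OC)c4c(c3)[C@H](C(=O)OCC)[C@H](c3ccc(OC(C)=O)c(OC)c3)O4)[C@H]2C(=O)OCC)ccc1OC(C)=O | intermediate
17 | (3S,4R,5R)-3-[(4-hydroxy-3-methoxyphenyl)methyl]-5-[(2R,3R)-2-(4-hydroxy-3-methoxyphenyl)-3-(hydroxymethyl)-7-methoxy-2,3-dihydro-1-benzofuran-5-yl]-4-(hydroxymethyl)oxolan-3-ol | COc1cc(C[C@@]2(O)CO[C@@H](c3cc(OC)c4c(c3)[C@H](CO)[C@H](c3ccc(O)c(OC)c3)O4)[C@H]2CO)ccc1O | target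

## Step count and least certain steps

Total: 10 steps. The longest linear sequence is 8 steps (steps 1–5, then 8–10). The ring-A branch (steps 6 and 7) joins at step 8.

**Step 8 (key step, proposed new method).** The most likely failures are insufficient facial discrimination at a ketone flanked by two methylene groups, direct alkylation of the enolate carbon at the bromomethyl carbon instead of carbonyl addition, and slow quaternisation of the catalyst nitrogen by the bromoketone. Fallback (known chemistry) sets out from 8 and 13 and returns at 15. The chiral catalyst is dropped and the annulation is run as the racemic interrupted Feist–Benary reaction known for simple α-haloketones (Et3N, THF, 0 °C → rt). Because C2′ and C3′ are already fixed, the two C4 configurations appear as diastereomers, 15 and the C4-epimeric dihydrofuran F1. These should be separable by preparative chromatography, or after step 9, where three contiguous centres enlarge the difference. Catalyst control is thus replaced by separation on the resident stereocentres, at the cost of about half the material.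

**Step 9.** The likely failures are incomplete reduction of the hindered tetrasubstituted alkene, or, if pressure is raised to force it, partial saturation of the electron-rich arenes and hydrogenolysis of the new benzylic C2–O1 bond. Fallback sets out from 15 and returns at 16. Surface adsorption is replaced by coordination-directed homogeneous hydrogenation with [Ir(cod)(PCy3)(py)]PF6 (monovalent iridium), H2 (1 atm), CH2Cl2, rt. The C4 hydroxyl binds the cationic metal and both hydrogens are delivered to its face, with no arene reduction or hydrogenolysis to be expected. No new compound arises (F0).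

**Step 4 (and the coupling before it).** The likely failures are capture of the rhodium carbenoid by the free formyl group (carbonyl ylide formation) in competition with the insertion, base-promoted addition of the diazoacetate to the formyl group during step 3, and erosion of cis- or enantioselectivity by the flanking 7′-methoxy group. Fallback sets out from 4 and returns at 7. The formyl group is masked before any diazo chemistry: CH(OMe)3, PPTS, MeOH gives the dimethyl acetal F2. The coupling of step 3 then gives the diazoester acetal F3. The insertion of step 4 gives the cis dihydrobenzofuran acetal F4. PPTS in acetone/H2O at rt returns 7.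

**Step 5.** The likely failures are aryl migration competing with hydride shift, since the aldehyde is electron-rich and aromatic, sluggish conversion, and Lewis-acid-induced ionisation at C2′ leading to loss of the cis arrangement. Fallback sets out from 7 and returns at 8. A Reformatsky addition (Zn, BrCH2CO2Et, THF, rt) gives the β-hydroxy ester F5 as a mixture of carbinol epimers. Oxidation with Dess–Martin periodinane (CH2Cl2, NaHCO3, rt) gives 8. Both operations are non-acidic and do not rely on a migration preference.

## Further compounds

F1 | step 8 | ethyl (2R,3S)-2-[4-(acetyloxy)-3-methoxyphenyl]-5-[(4R)-4-{[4-(acetyloxy)-3-methoxyphenyl]methyl}-3-(ethoxycarbonyl)-4-hydroxy-4,5-dihydrofuran-2-yl]-7-methoxy-2,3-dihydro-1-benzofuran-3-carboxylate | COc1cc(C[C@]2(O)COC(c3cc(OC)c4c(c3)[C@H](C(=O)OCC)[C@H](c3ccc(OC(C)=O)c(OC)c3)O4)=C2C(=O)OCC)ccc1OC(C)=O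
F0 | step 9 | none | none
F2 | step 4 | 4-{[4-(dimethoxymethyl)-2-iodo-6-methoxyphenoxy]methyl}-2-methoxyphenyl acetate | COc1cc(C(OC)OC)cc(I)c1OCc1ccc(OC(C)=O)c(OC)c1
F3 | step 4 | ethyl 2-[2-{[4-(acetyloxy)-3-methoxyphenyl]methoxy}-5-(dimethoxymethyl)-3-methoxyphenyl]-2-diazoacetate | CCOC(=O)C(=[N+]=[N-])c1cc(C(OC)OC)cc(OC)c1OCc1ccc(OC(C)=O)c(OC)c1
F4 | step 4 | ethyl cis-(2R,3S)-2-[4-(acetyloxy)-3-methoxyphenyl]-5-(dimethoxymethyl)-7-methoxy-2,3-dihydro-1-benzofuran-3-carboxylate | COC(OC)c1cc(OC)c2c(c1)[C@H](C(=O)OCC)[C@H](c1ccc(OC(C)=O)c(OC)c1)O2
F5 | step 5 | ethyl (2R,3S)-2-[4-(acetyloxy)-3-methoxyphenyl]-5-(3-ethoxy-1-hydroxy-3-oxopropyl)-7-methoxy-2,3-dihydro-1-benzofuran-3-carboxylate (both carbinol epimers) | CCOC(=O)CC(O)c1cc(OC)c2c(c1)[C@H](C(=O)OCC)[C@H](c1ccc(OC(C)=O)c(OC)c1)O2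
A1 | alternative 1 | 3-[(4-hydroxy-3-methoxyphenyl)methyl]-3-(triethylsilyloxy)cyclobutan-1-one | COc1cc(CC2(O[Si](CC)(CC)CC)CC(=O)C2)ccc1O
A2 | alternative 1 | (4S)-4-[(4-hydroxy-3-methoxyphenyl)methyl]-4-(triethylsilyloxy)oxolan-2-one | COc1cc(C[C@@]2(O[Si](CC)(CC)CC)COC(=O)C2)ccc1O
A3 | alternative 2 | methyl 2-[5-bromo-2-{[4-(tert-butyldimethylsilyloxy)-3-methoxyphenyl]methoxy}-3-methoxyphenyl]-2-diazoacetate | COC(=O)C(=[N+]=[N-])c1cc(Br)cc(OC)c1OCc1ccc(O[Si](C)(C)C(C)(C)C)c(OC)c1
A4 | alternative 2 | methyl cis-(2R,3S)-5-bromo-2-[4-(tert-butyldimethylsilyloxy)-3-methoxyphenyl]-7-methoxy-2,3-dihydro-1-benzofuran-3-carboxylate | Brc1cc(OC)c2c(c1)[C@H](C(=O)OC)[C@H](c1ccc(O[Si](C)(C)C(C)(C)C)c(OC)c1)O2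
A5 | alternative 3 | 4-[4-(tert-butyldimethylsilyloxy)-3-methoxyphenyl]-1-[cis-(2R,3R)-2-[4-(tert-butyldimethylsilyloxy)-3-methoxyphenyl]-3-{[(tert-butyldimethylsilyl)oxy]methyl}-7-methoxy-2,3-dihydro-1-benzofuran-5-yl]but-2-yn-1-ol, carbinol configured as C2 of the target | COc1cc(CC#C[C@@H](O)c2cc(OC)c3c(c2)[C@H](CO[Si](C)(C)C(C)(C)C)[C@H](c2ccc(O[Si](C)(C)C(C)(C)C)c(OC)c2)O3)ccc1O[Si](C)(C)C(C)(C)C
A6 | alternative 3 | (isopropoxydimethylsilyl)methylmagnesium chloride | CC(C)O[Si](C)(C)C[Mg]Cl
A7 | alternative 3 | 3-{[4-(tert-butyldimethylsilyloxy)-3-methoxyphenyl]methyl}-4-{[dimethyl(propan-2-yloxy)silyl]methyl}-5-[cis-(2R,3R)-2-[4-(tert-butyldimethylsilyloxy)-3-methoxyphenyl]-3-{[(tert-butyldimethylsilyl)oxy]methyl}-7-methoxy-2,3-dihydro-1-benzofuran-5-yl]furan-2(5H)-one, C5 configured as C2 of the target | COc1cc(CC2=C(C[Si](C)(C)OC(C)C)[C@H](c3cc(OC)c4c(c3)[C@H](CO[Si](C)(C)C(C)(C)C)[C@H](c3ccc(O[Si](C)(C)C(C)(C)C)c(OC)c3)O4)OC2=O)ccc1O[Si](C)(C)C(C)(C)C
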